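**Plan**
- Retrosynthesis: the two terminal CH=CH2 bonds of the allyl groups are cut first (to a bis-arylacetaldehyde), then the two ring A–ring B biaryl bonds, then the C2–aryl bond of the dioxane, the O1–C(=O) bond of a dioxanone, the aryl–C(=O) bond at the later C6, and last the O4–C3 ether bond between two lactate units.
- Enabling feature: each outer phenol ring (ring B) carries, para to its OH, a CH2–CH=CH2 chain. This terminal alkene is the one-carbon homologue of ArCH2–CHO, and that two-carbon chain with its para phenol is tyrosol.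
- Forward order: lactate ether, C2-symmetric cyclic anhydride, opening by one aryl, lactonisation to the 1,4-dioxan-2-one (the only ring that has to be built), second aryl at the anomeric carbon to give the dioxane core, two-fold Suzuki coupling with a tyrosol boronate, oxidation, double Wittig methylenation, detosylation.
- Stereochemistry: C3 and C5 come from ethyl (R)-lactate (retained) and ethyl (S)-lactate (inverted by SN2). C6 comes from a catalyst-controlled transfer hydrogenation. C2 comes from axial attack of an arylzinc on the ring oxocarbenium ion, anti to the C3 methyl.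

Key step: step 16

Remark: the target is read as the C2-symmetric all-trans dioxane (aryl and methyl trans at C2/C3 and at C5/C6, the two aryl groups trans across O1), which is what (2R,3R,5R,6R) means here. Ts is 4-methylbenzenesulfonyl, and 2-bromo-4-iodophenol is taken as commercial.

Step 1
Reactants: 1 ethyl (S)-lactate
Product: 2 ethyl (2S)-2-[(trifluoromethylsulfonyl)oxy]propanoate
Conditions: (CF3SO2)2O, 2,6-lutidine, CH2Cl2, −78 → 0 °C
Reagents that add atoms: trifluoromethanesulfonic anhydride, O=S(=O)(OS(=O)(=O)C(F)(F)F)C(F)(F)F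
Why: O-sulfonylation (triflate formation) touches only the O–H bond, so the S centre is kept and the α-carbon becomes a highly reactive SN2 electrophile.

Step 2
Reactants: 3 ethyl (R)-lactate; 2 ethyl (2S)-2-[(trifluoromethylsulfonyl)oxy]propanoate
Product: 4 diethyl (2R,2'R)-2,2'-oxydipropanoate
Conditions: 3, NaH, THF, −20 °C; then 2, −20 → 0 °C
Reagents that add atoms: none
Why: Williamson ether synthesis in which the sodium alkoxide of 3 (its R centre untouched) displaces the carbonyl-activated α-triflate of 2 by SN2 with inversion (S to R), so both CH(CH3) carbons of the ether, the later C3 and C5, should be R, the cold conditions letting substitution outrun ester enolisation.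

Step 3
Reactants: 4 diethyl (2R,2'R)-2,2'-oxydipropanoate
Product: 5 (2R,2'R)-2,2'-oxydipropanoic acid
Conditions: LiOH·H2O, THF/H2O, 0 °C; then aq. HCl
Reagents that add atoms: lithium hydroxide (hydroxide oxygen), [Li+].[OH-]
Why: Saponification is acyl substitution at the ester carbonyl, and the carboxylates formed resist enolisation under cold LiOH, so the two α-alkoxy stereocentres should survive.

Step 4
Reactants: 5 (2R,2'R)-2,2'-oxydipropanoic acid
Product: 6 (3R,5R)-3,5-dimethyl-1,4-dioxane-2,6-dione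
Conditions: (CF3CO)2O, CH2Cl2, 0 °C → rt; evaporate
Reagents that add atoms: none
Why: Cyclodehydration of the 1,5-diacid through its mixed trifluoroacetic anhydride gives the six-membered cyclic anhydride under cold, acid-side conditions that should not epimerise the α-centres, and the trans-dimethyl anhydride is C2-symmetric so its two carbonyl groups are equivalent.

Step 5
Reactants: 7 2-bromo-4-iodophenol
Product: 8 2-bromo-4-iodophenyl 4-methylbenzenesulfonate
Conditions: TsCl, K2CO3, acetone, rt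
Reagents that add atoms: 4-methylbenzenesulfonyl chloride, Cc1ccc(cc1)S(Cl)(=O)=O
Why: O-sulfonylation of the phenoxide (Schotten–Baumann-type tosylation) installs a group that tolerates organometallic, hydride, palladium and ylide chemistry and, being electron-withdrawing, later protects the benzylic ether carbons from ionisation.

Step 6
Reactants: 6 (3R,5R)-3,5-dimethyl-1,4-dioxane-2,6-dione; 8 2-bromo-4-iodophenyl 4-methylbenzenesulfonate
Product: 10 (2R)-2-{[(2R)-1-[3-bromo-4-(tosyloxy)phenyl]-1-oxopropan-2-yl]oxy}propanoic acid, via arylmagnesium chloride 9 (not isolated)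
Conditions: 8, i-PrMgCl·LiCl, THF, −40 °C; then add to 6, THF, −78 → −30 °C; aq. HCl
Reagents that add atoms: none
Why: Iodine–magnesium exchange takes place at the C–I bond only (far faster than at C–Br, sulfonate untouched at −40 °C), and the aryl Grignard reagent opens the cyclic anhydride once by nucleophilic acyl substitution because the magnesium carboxylate formed and the low temperature hold back a second addition, the C2 symmetry of 6 guaranteeing a single keto acid.

Step 7
Reactants: 10 (2R)-2-{[(2R)-1-[3-bromo-4-(tosyloxy)phenyl]-1-oxopropan-2-yl]oxy}propanoic acid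
Product: 12 (3R,5R,6R)-6-[3-bromo-4-(tosyloxy)phenyl]-3,5-dimethyl-1,4-dioxan-2-one, via threo hydroxy acid 11 (not isolated)
Conditions: RuCl[(S,S)-TsDPEN](p-cymene) (cat.), HCO2H/Et3N (5:2), EtOAc, 25 °C; then TsOH·H2O (cat.), toluene, 50 °C
Reagents that add atoms: none
Why: Noyori asymmetric transfer hydrogenation with the (S,S) catalyst should deliver hydride to the aryl ketone face that gives the (R)-carbinol (catalyst control, reinforced by the Felkin–Anh preference of an α-alkoxy ketone for the syn product), and the δ-hydroxy acid then lactonises under acid catalysis with retention at C6 because only the acyl C–O bond is formed.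

Step 8
Reactants: 12 (3R,5R,6R)-6-[3-bromo-4-(tosyloxy)phenyl]-3,5-dimethyl-1,4-dioxan-2-one
Product: 13 (3R,5R,6R)-6-[3-bromo-4-(tosyloxy)phenyl]-3,5-dimethyl-1,4-dioxan-2-ol (both C2 epimers)
Conditions: i-Bu2AlH, CH2Cl2, −78 °C; aq. KNaC4H4O6 (potassium sodium tartrate) work-up
Reagents that add atoms: none
Why: Partial reduction of a lactone with one hydride equivalent at −78 °C stops at the aluminium hemiacetal and gives the lactol on work-up, the new anomeric centre being erased two steps later.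

Step 9
Reactants: 13 (3R,5R,6R)-6-[3-bromo-4-(tosyloxy)phenyl]-3,5-dimethyl-1,4-dioxan-2-ol
Product: 14 (3R,5R,6R)-6-[3-bromo-4-(tosyloxy)phenyl]-3,5-dimethyl-2-(phenylsulfonyl)-1,4-dioxane (both C2 epimers)
Conditions: PhSO2H, CaCl2, CH2Cl2, rt
Reagents that add atoms: benzenesulfinic acid, OS(=O)c1ccccc1
Why: Acid-mediated exchange of the anomeric hydroxyl for sulfinate through the ring oxocarbenium ion is the standard preparation of 2-(phenylsulfonyl) cyclic ethers and gives a stable anomeric leaving group whose configuration does not matter.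

Step 10
Reactants: 14 (3R,5R,6R)-6-[3-bromo-4-(tosyloxy)phenyl]-3,5-dimethyl-2-(phenylsulfonyl)-1,4-dioxane; 8 2-bromo-4-iodophenyl 4-methylbenzenesulfonate
Product: 17 (2R,3R,5R,6R)-2,6-bis[3-bromo-4-(tosyloxy)phenyl]-3,5-dimethyl-1,4-dioxane, via arylmagnesium bromide 15 (not isolated), via arylzinc bromide 16 (not isolated)
Conditions: 8, i-PrMgBr, THF, −40 °C; ZnBr2, −40 → 0 °C; then 14, THF, 0 → 40 °C; dilute aq. HCl
Reagents that add atoms: none
Why: Iodine–magnesium exchange of the electron-poor aryl iodide with i-PrMgBr followed by transmetalation to ZnBr2 gives the arylzinc bromide together with MgBr2 in an all-bromide medium, the Lewis-acidic salts ionise the anomeric sulfone to the cyclic oxocarbenium ion, and the arylzinc attacks C2 (the known substitution of 2-sulfonyl cyclic ethers by Grignard-derived organozinc reagents); because the favoured half-chair has the C6 aryl and C5 methyl pseudo-equatorial and the C3 methyl pseudo-axial, axial attack through a chair-like transition state comes anti to that methyl and should set C2 as R, trans to both the C3 methyl and the C6 aryl.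

Step 11
Reactants: 18 tyrosol
Product: 19 2-bromo-4-(2-hydroxyethyl)phenol
Conditions: NBS, MeCN, −10 → 0 °C
Reagents that add atoms: N-bromosuccinimide, O=C1CCC(=O)N1Br
Why: Electrophilic aromatic bromination of a para-substituted phenol occurs ortho to the hydroxyl, and one equivalent of NBS in the cold should stop at the monobromide.

Step 12
Reactants: 19 2-bromo-4-(2-hydroxyethyl)phenol
Product: 20 2-bromo-4-(2-hydroxyethyl)phenyl 4-methylbenzenesulfonate
Conditions: TsCl, K2CO3, acetone, rt
Reagents that add atoms: 4-methylbenzenesulfonyl chloride, Cc1ccc(cc1)S(Cl)(=O)=O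
Why: Carbonate ionises only the phenol, so the chemoselective O-sulfonylation takes the phenoxide and leaves the neutral primary alcohol free.

Step 13
Reactants: 20 2-bromo-4-(2-hydroxyethyl)phenyl 4-methylbenzenesulfonate
Product: 21 4-(2-hydroxyethyl)-2-(4,4,5,5-tetramethyl-1,3,2-dioxaborolan-2-yl)phenyl 4-methylbenzenesulfonate
Conditions: B2pin2, Pd(dppf)Cl2·CH2Cl2 (cat.), KOAc, 1,4-dioxane, 85 °C
Reagents that add atoms: bis(pinacolato)diboron, CC1(C)OB(OC1(C)C)B1OC(C)(C)C(C)(C)O1
Why: Miyaura borylation (oxidative addition into C–Br, acetate-assisted transmetalation with the diboron, reductive elimination) tolerates the free alcohol and the aryl sulfonate.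

Step 14
Reactants: 17 (2R,3R,5R,6R)-2,6-bis[3-bromo-4-(tosyloxy)phenyl]-3,5-dimethyl-1,4-dioxane; 21 4-(2-hydroxyethyl)-2-(4,4,5,5-tetramethyl-1,3,2-dioxaborolan-2-yl)phenyl 4-methylbenzenesulfonate
Product: 22 (2R,3R,5R,6R)-2,6-bis[5'-(2-hydroxyethyl)-2',6-bis(tosyloxy)biphenyl-3-yl]-3,5-dimethyl-1,4-dioxane
Conditions: 21 (2.4 equiv), Pd(OAc)2 (cat.), SPhos, K3PO4, toluene/H2O, 70 °C
Reagents that add atoms: boronate 21 (second equivalent, one molecule of 21 being taken up at each C–Br bond), OCCc1ccc(OS(=O)(=O)c2ccc(C)cc2)c(c1)B1OC(C)(C)C(C)(C)O1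
Why: Two-fold Suzuki–Miyaura coupling in which each of the two equivalent C–Br bonds of the C2-symmetric dibromide takes up one molecule of 21, the bulky, electron-rich SPhos ligand promoting oxidative addition at C–Br (the aryl sulfonates being far slower) and the union of two ortho-substituted partners, while the mild phosphate base leaves sulfonates, alcohols and the dioxane stereocentres alone.

Step 15
Reactants: 22 (2R,3R,5R,6R)-2,6-bis[5'-(2-hydroxyethyl)-2',6-bis(tosyloxy)biphenyl-3-yl]-3,5-dimethyl-1,4-dioxane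
Product: 23 (2R,3R,5R,6R)-2,6-bis[5'-(2-oxoethyl)-2',6-bis(tosyloxy)biphenyl-3-yl]-3,5-dimethyl-1,4-dioxane
Conditions: Dess–Martin periodinane, NaHCO3, CH2Cl2, 0 °C → rt; used crude
Reagents that add atoms: none
Why: Dess–Martin oxidation converts both primary alcohols into aldehydes under buffered, non-enolising conditions without over-oxidation, and the labile arylacetaldehydes are carried on at once.

Step 16
Reactants: 23 (2R,3R,5R,6R)-2,6-bis[5'-(2-oxoethyl)-2',6-bis(tosyloxy)biphenyl-3-yl]-3,5-dimethyl-1,4-dioxane; 24 methyltriphenylphosphonium bromide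
Product: 26 (2R,3R,5R,6R)-2,6-bis[5'-allyl-2',6-bis(tosyloxy)biphenyl-3-yl]-3,5-dimethyl-1,4-dioxane, via methylenetriphenylphosphorane 25 (not isolated)
Conditions: 24, KN(SiMe3)2, THF, 0 °C; then 23, −78 → 0 °C
Reagents that add atoms: methylenetriphenylphosphorane 25 (made in the flask from 24), C=P(c1ccccc1)(c1ccccc1)c1ccccc1
Why: Each formyl group undergoes [2+2] addition with the non-stabilised ylide 25 to an oxaphosphetane that collapses by cycloreversion to the alkene and Ph3PO, so each new C=CH2 bond joins a former carbonyl carbon to the ylide carbon and can only be terminal. This is the Wittig methylenation of arylacetaldehydes to allylarenes, run in two directions on a C2-symmetric dialdehyde whose two ends are equivalent, one molecule of ylide being consumed at each end. No ring closes and no stereocentre is made or touched, the four dioxane centres lying far from the reacting carbons. The selectivity needed is chemoselectivity: addition to C=O must outrun deprotonation at the acidic ArCH2–CHO position and any attack on the four aryl sulfonates. It is secured by a lithium-free ylide made with a slight deficit of KN(SiMe3)2 so that no free amide base remains, by adding the dialdehyde to excess ylide at −78 °C, and by the high electrophilicity of the unhindered aldehydes. Making the alkenes only now keeps them away from the hydride, palladium, Lewis-acid and oxidising steps, through which the saturated hydroxyethyl chains pass unchanged.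

Step 17
Reactants: 26 (2R,3R,5R,6R)-2,6-bis[5'-allyl-2',6-bis(tosyloxy)biphenyl-3-yl]-3,5-dimethyl-1,4-dioxane
Product: 27 (2R,3R,5R,6R)-2,6-bis(5'-allyl-2',6-dihydroxybiphenyl-3-yl)-3,5-dimethyl-1,4-dioxane
Conditions: Mg turnings, MeOH/THF, rt; aq. NH4Cl
Reagents that add atoms: none
Why: Magnesium in methanol cleaves the four aryl sulfonate S–O bonds by single-electron transfer (reductive desulfonylation) at room temperature, which should free the phenols without touching the isolated terminal alkenes or the dioxane, whose para-hydroxybenzylic ether centres would be at risk under hot alkali or acid.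

**Compound list**
1 | ethyl (S)-lactate | CCOC(=O)[C@H](C)O | starting material
2 | ethyl (2S)-2-[(trifluoromethylsulfonyl)oxy]propanoate | CCOC(=O)[C@H](C)OS(=O)(=O)C(F)(F)F | intermediate
3 | ethyl (R)-lactate | CCOC(=O)[C@@H](C)O | starting material
4 | diethyl (2R,2'R)-2,2'-oxydipropanoate | CCOC(=O)[C@@H](C)O[C@H](C)C(=O)OCC | intermediate
5 | (2R,2'R)-2,2'-oxydipropanoic acid | OC(=O)[C@@H](C)O[C@H](C)C(=O)O | intermediate
6 | (3R,5R)-3,5-dimethyl-1,4-dioxane-2,6-dione | O=C1[C@@H](C)O[C@H](C)C(=O)O1 | intermediate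
7 | 2-bromo-4-iodophenol | Oc1ccc(I)cc1Br | starting material
8 | 2-bromo-4-iodophenyl 4-methylbenzenesulfonate | Cc1ccc(cc1)S(=O)(=O)Oc1ccc(I)cc1Br | intermediate
9 | [3-bromo-4-(tosyloxy)phenyl]magnesium chloride (LiCl complex) | Cc1ccc(cc1)S(=O)(=O)Oc1ccc([Mg]Cl)cc1Br | intermediate
10 | (2R)-2-{[(2R)-1-[3-bromo-4-(tosyloxy)phenyl]-1-oxopropan-2-yl]oxy}propanoic acid | Cc1ccc(cc1)S(=O)(=O)Oc1ccc(cc1Br)C(=O)[C@@H](C)O[C@H](C)C(=O)O | intermediate
11 | (2R)-2-{[(1R,2R)-1-[3-bromo-4-(tosyloxy)phenyl]-1-hydroxypropan-2-yl]oxy}propanoic acid | Cc1ccc(cc1)S(=O)(=O)Oc1ccc(cc1Br)[C@@H](O)[C@@H](C)O[C@H](C)C(=O)O | intermediate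
12 | (3R,5R,6R)-6-[3-bromo-4-(tosyloxy)phenyl]-3,5-dimethyl-1,4-dioxan-2-one | Cc1ccc(cc1)S(=O)(=O)Oc1ccc(cc1Br)[C@H]1OC(=O)[C@@H](C)O[C@@H]1C | intermediate
13 | (3R,5R,6R)-6-[3-bromo-4-(tosyloxy)phenyl]-3,5-dimethyl-1,4-dioxan-2-ol (both C2 epimers) | Cc1ccc(cc1)S(=O)(=O)Oc1ccc(cc1Br)[C@H]1OC(O)[C@@H](C)O[C@@H]1C | intermediate
14 | (3R,5R,6R)-6-[3-bromo-4-(tosyloxy)phenyl]-3,5-dimethyl-2-(phenylsulfonyl)-1,4-dioxane (both C2 epimers) | Cc1ccc(cc1)S(=O)(=O)Oc1ccc(cc1Br)[C@H]1OC([C@@H](C)O[C@@H]1C)S(=O)(=O)c1ccccc1 | intermediate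
15 | [3-bromo-4-(tosyloxy)phenyl]magnesium bromide | Cc1ccc(cc1)S(=O)(=O)Oc1ccc([Mg]Br)cc1Br | intermediate
16 | [3-bromo-4-(tosyloxy)phenyl]zinc bromide | Cc1ccc(cc1)S(=O)(=O)Oc1ccc([Zn]Br)cc1Br | intermediate
17 | (2R,3R,5R,6R)-2,6-bis[3-bromo-4-(tosyloxy)phenyl]-3,5-dimethyl-1,4-dioxane | Cc1ccc(cc1)S(=O)(=O)Oc1ccc(cc1Br)[C@H]1O[C@H](c2ccc(OS(=O)(=O)c3ccc(C)cc3)c(Br)c2)[C@@H](C)O[C@@H]1C | intermediate
18 | tyrosol | OCCc1ccc(O)cc1 | starting material
19 | 2-bromo-4-(2-hydroxyethyl)phenol | OCCc1ccc(O)c(Br)c1 | intermediate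
20 | 2-bromo-4-(2-hydroxyethyl)phenyl 4-methylbenzenesulfonate | OCCc1ccc(OS(=O)(=O)c2ccc(C)cc2)c(Br)c1 | intermediate
21 | 4-(2-hydroxyethyl)-2-(4,4,5,5-tetramethyl-1,3,2-dioxaborolan-2-yl)phenyl 4-methylbenzenesulfonate | OCCc1ccc(OS(=O)(=O)c2ccc(C)cc2)c(c1)B1OC(C)(C)C(C)(C)O1 | intermediate
22 | (2R,3R,5R,6R)-2,6-bis[5'-(2-hydroxyethyl)-2',6-bis(tosyloxy)biphenyl-3-yl]-3,5-dimethyl-1,4-dioxane | OCCc1ccc(OS(=O)(=O)c6ccc(C)cc6)c(-c2cc([C@H]3O[C@H](c4ccc(OS(=O)(=O)c6ccc(C)cc6)c(-c5cc(CCO)ccc5OS(=O)(=O)c6ccc(C)cc6)c4)[C@@H](C)O[C@@H]3C)ccc2OS(=O)(=O)c6ccc(C)cc6)c1 | intermediate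
23 | (2R,3R,5R,6R)-2,6-bis[5'-(2-oxoethyl)-2',6-bis(tosyloxy)biphenyl-3-yl]-3,5-dimethyl-1,4-dioxane | O=CCc1ccc(OS(=O)(=O)c6ccc(C)cc6)c(-c2cc([C@H]3O[C@H](c4ccc(OS(=O)(=O)c6ccc(C)cc6)c(-c5cc(CC=O)ccc5OS(=O)(=O)c6ccc(C)cc6)c4)[C@@H](C)O[C@@H]3C)ccc2OS(=O)(=O)c6ccc(C)cc6)c1 | intermediate
24 | methyltriphenylphosphonium bromide | C[P+](c1ccccc1)(c1ccccc1)c1ccccc1.[Br-] | starting material
25 | methylenetriphenylphosphorane | C=P(c1ccccc1)(c1ccccc1)c1ccccc1 | intermediate
26 | (2R,3R,5R,6R)-2,6-bis[5'-allyl-2',6-bis(tosyloxy)biphenyl-3-yl]-3,5-dimethyl-1,4-dioxane | C=CCc1ccc(OS(=O)(=O)c6ccc(C)cc6)c(-c2cc([C@H]3O[C@H](c4ccc(OS(=O)(=O)c6ccc(C)cc6)c(-c5cc(CC=C)ccc5OS(=O)(=O)c6ccc(C)cc6)c4)[C@@H](C)O[C@@H]3C)ccc2OS(=O)(=O)c6ccc(C)cc6)c1 | intermediate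
27 | (2R,3R,5R,6R)-2,6-bis(5'-allyl-2',6-dihydroxybiphenyl-3-yl)-3,5-dimethyl-1,4-dioxane | C=CCc1ccc(O)c(-c2cc([C@H]3O[C@H](c4ccc(O)c(-c5cc(CC=C)ccc5O)c4)[C@@H](C)O[C@@H]3C)ccc2O)c1 | target

**Count**
Total step count: 17. Longest linear sequence: 13 steps (steps 1–4, 6–10, 14–17).

**Steps most likely to fail**

Step 10. The anomeric sulfone may ionise sluggishly because O4 withdraws electron density from the oxocarbenium carbon. The cation may also lose the C3 proton to an enol ether, or the electron-poor arylzinc may add too slowly or with eroded facial selectivity. The fallback gives up the oxocarbenium route and closes the O1–C2 bond by SN2, setting out from lactone 12. Aminolysis with MeNH(OMe)·HCl and i-PrMgCl gives (2R)-2-{[(1R,2R)-1-[3-bromo-4-(tosyloxy)phenyl]-1-hydroxypropan-2-yl]oxy}-N-methoxy-N-methylpropanamide F1. Silylation with t-BuMe2SiCl and imidazole gives the silyl ether F2. Arylmagnesium chloride 9, made from 8 as in step 6, converts the Weinreb amide into the aryl ketone F3. Chelation-controlled reduction with Zn(BH4)2 gives the anti (1S) benzylic alcohol F4, and MsCl/Et3N gives the mesylate F5. Bu4NF then removes the silyl group, and the C6 alkoxide displaces the mesylate with inversion (S to R) in a 6-exo-tet closure, which returns the route to 17.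

Step 16. The basic ylide may deprotonate the arylacetaldehydes, leading to aldol condensation or loss of the dialdehyde before olefination. The fallback keeps the same one-carbon olefination of 23 but makes it a Peterson sequence with a far less basic nucleophile. Me3SiCH2MgCl with CeCl3 in THF at −78 °C adds to both formyl groups to give the bis(β-hydroxysilane) (2R,3R,5R,6R)-2,6-bis{5'-[2-hydroxy-3-(trimethylsilyl)propyl]-2',6-bis(tosyloxy)biphenyl-3-yl}-3,5-dimethyl-1,4-dioxane F6. Acid-promoted elimination with BF3·OEt2 in CH2Cl2 then gives 26.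

Step 7. The ketone α-centre may epimerise in the formic acid/amine medium before hydride transfer, catalyst control may be incomplete, or the centre next to the lactone carbonyl may epimerise during ring closure. The fallback sets out from keto acid 10 and sets C6 by substrate control followed by inversion. Zn(BH4)2 in Et2O at −20 °C reduces the chelated α-alkoxy ketone to the anti product, (2R)-2-{[(1S,2R)-1-[3-bromo-4-(tosyloxy)phenyl]-1-hydroxypropan-2-yl]oxy}propanoic acid F7. Mitsunobu lactonisation (PPh3, diisopropyl azodicarboxylate, dilute THF) then closes the ring with inversion at the benzylic carbon and returns to 12.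

**Further compounds**
F1 | step 10 | (2R)-2-{[(1R,2R)-1-[3-bromo-4-(tosyloxy)phenyl]-1-hydroxypropan-2-yl]oxy}-N-methoxy-N-methylpropanamide | Cc1ccc(cc1)S(=O)(=O)Oc1ccc(cc1Br)[C@@H](O)[C@@H](C)O[C@H](C)C(=O)N(C)OC
F2 | step 10 | (2R)-2-{[(1R,2R)-1-[3-bromo-4-(tosyloxy)phenyl]-1-(tert-butyldimethylsilyloxy)propan-2-yl]oxy}-N-methoxy-N-methylpropanamide | Cc1ccc(cc1)S(=O)(=O)Oc1ccc(cc1Br)[C@@H](O[Si](C)(C)C(C)(C)C)[C@@H](C)O[C@H](C)C(=O)N(C)OC
F3 | step 10 | (2R)-2-{[(1R,2R)-1-[3-bromo-4-(tosyloxy)phenyl]-1-(tert-butyldimethylsilyloxy)propan-2-yl]oxy}-1-[3-bromo-4-(tosyloxy)phenyl]propan-1-one | Cc1ccc(cc1)S(=O)(=O)Oc1ccc(cc1Br)[C@@H](O[Si](C)(C)C(C)(C)C)[C@@H](C)O[C@H](C)C(=O)c1ccc(OS(=O)(=O)c2ccc(C)cc2)c(Br)c1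
F4 | step 10 | (1S,2R)-2-{[(1R,2R)-1-[3-bromo-4-(tosyloxy)phenyl]-1-(tert-butyldimethylsilyloxy)propan-2-yl]oxy}-1-[3-bromo-4-(tosyloxy)phenyl]propan-1-ol | Cc1ccc(cc1)S(=O)(=O)Oc1ccc(cc1Br)[C@@H](O[Si](C)(C)C(C)(C)C)[C@@H](C)O[C@H](C)[C@@H](O)c1ccc(OS(=O)(=O)c2ccc(C)cc2)c(Br)c1
F5 | step 10 | (1S,2R)-2-{[(1R,2R)-1-[3-bromo-4-(tosyloxy)phenyl]-1-(tert-butyldimethylsilyloxy)propan-2-yl]oxy}-1-[3-bromo-4-(tosyloxy)phenyl]propyl methanesulfonate | Cc1ccc(cc1)S(=O)(=O)Oc1ccc(cc1Br)[C@@H](O[Si](C)(C)C(C)(C)C)[C@@H](C)O[C@H](C)[C@@H](OS(C)(=O)=O)c1ccc(OS(=O)(=O)c2ccc(C)cc2)c(Br)c1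
F6 | step 16 | (2R,3R,5R,6R)-2,6-bis{5'-[2-hydroxy-3-(trimethylsilyl)propyl]-2',6-bis(tosyloxy)biphenyl-3-yl}-3,5-dimethyl-1,4-dioxane (carbinol epimers) | C[Si](C)(C)CC(O)Cc1ccc(OS(=O)(=O)c6ccc(C)cc6)c(-c2cc([C@H]3O[C@H](c4ccc(OS(=O)(=O)c6ccc(C)cc6)c(-c5cc(CC(O)C[Si](C)(C)C)ccc5OS(=O)(=O)c6ccc(C)cc6)c4)[C@@H](C)O[C@@H]3C)ccc2OS(=O)(=O)c6ccc(C)cc6)c1
F7 | step 7 | (2R)-2-{[(1S,2R)-1-[3-bromo-4-(tosyloxy)phenyl]-1-hydroxypropan-2-yl]oxy}propanoic acid | Cc1ccc(cc1)S(=O)(=O)Oc1ccc(cc1Br)[C@H](O)[C@@H](C)O[C@H](C)C(=O)O
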